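The vessel is closed, stirred and isothermal, and the last recipe below is the flask in question.

| flask | electrophile | nucleophile | free base | protic impurity | remark | time |
|---|---|---|---|---|---|---|
| Sunday's | 0.30 M | 0.22 M | 0.24 M | 6 mM | run made earlier |  |
| Tuesday's | 0.30 M | 0.49 M | 0.24 M | 6 mM | run made earlier |  |
| Monday's | 0.30 M | 0.33 M | 0.24 M | 12 mM | run made earlier |  |
| flask | 0.30 M | 0.330 M | 0.240 M | 6.00 mM |  | 6.0 d |

| run | time / d | electrophile / % | target / % |
|---|---|---|---|
| Sunday's | 0.625 | 20.1 | 30.3 |
| Sunday's | 1.25 | 18.7 | 33.6 |
| Sunday's | 1.67 | 19.5 | 36.1 |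
| Sunday's | 2.50 | 18.1 | 37.8 |
| Sunday's | 3.00 | 18.1 | 38.0 |
| Sunday's | 4.00 | 17.8 | 38.4 |
| Tuesday's | 0.250 | 17.1 | 47.3 |
| Tuesday's | 0.625 | 9.7 | 59.5 |
| Tuesday's | 1.25 | 8.8 | 68.0 |
| Tuesday's | 2.08 | 6.7 | 74.4 |
| Tuesday's | 3.00 | 6.6 | 76.5 |
| Tuesday's | 4.00 | 5.6 | 77.2 |
| Monday's | 0.333 | 19.7 | 37.3 |
| Monday's | 0.833 | 15.5 | 46.0 |
| Monday's | 1.67 | 14.2 | 50.3 |
| Monday's | 2.50 | 12.9 | 52.9 |
| Monday's | 4.00 | 13.4 | 53.9 |

(scatter of a reading: 0.5 percentage points)

- the earlier runs were read with a standard deviation of 0.5 percentage points
- what has gone from electrophile into another species counts as reacted, even if it can come back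
- the earlier runs do not show how much of nucleophile is bound; that part of a forecast is a guess

- part of the electrophile that has reacted at 6.0 d
- share of the unused nucleophile that is free and not bound as protonated nucleophile, at 6.0 d

Start with the main step by itself: electrophile plus nucleophile gives target. The flask has 0.330 M of nucleophile against 0.30 M of electrophile, so this step alone reckons target at 100% of the electrophile. Yet Monday's run, with the same electrophile and nucleophile but more impurity, reads 53.9% of target at its last reading.

Now add a fork. Follow one nucleophile molecule: it couples, or it is bound as protonated nucleophile by the proton a coupling sets loose. My own assumption is that each impurity molecule removes one nucleophile first. Call s the 0.508 moles of target per mole of usable nucleophile (charge minus impurity), here from Monday's last reading. That is about half, and Sunday's and Tuesday's last readings give 0.538 and 0.479. Those three values belong to nucleophile charges of 0.22 M, 0.49 M and, for the first one I took, 0.33 M, which is the flask's charge, so I keep Monday's value. I therefore treat the nucleophile, though charged above the electrophile, as the limiting reagent, and I reckon the flask's target at 54.9%.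

Add the last process: some unseen reservoir holds electrophile. On Monday's last reading, free electrophile is f = 0.291 of what is not target. Taking the same f for the flask, I reckon c, the part of its electrophile reacted at 6.0 d, at 86.9%.

The forecast puts c at 87% (85.3% to 88.7%), on the ground that “each coupling releases a proton that ties up a second nucleophile”. For fr, the share of the unused nucleophile that is free at that time, it gives 8% (2% to 25%) and calls this a guess.

The flask gives c = 88.6% and fr = 5.63%, both inside those ranges.

    electrophile ⇌ dormant form (K = 2.33, k = 5.86 × 10⁻⁵ s⁻¹)
    nucleophile + protic impurity → quenched reagent (k = 0.0219 L mol⁻¹ s⁻¹)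
    acid set free + free base ⇌ salt of the base (K = 120 L mol⁻¹, k = 0.00370 L mol⁻¹ s⁻¹)
    acid set free + target → side product (k = 3.10 × 10⁻⁴ L mol⁻¹ s⁻¹)
    electrophile + nucleophile → acid set free + target (k = 1.72 × 10⁻⁴ L mol⁻¹ s⁻¹)
    nucleophile + acid set free ⇌ protonated nucleophile, settled at all times (K = 13000 L mol⁻¹)

In the flask, by 0.600 d the coupling had 70% of its turnover up to 6.0 d behind it, with target at 43.0% and dormant form at 41.3%. From 3.00 d to 6.00 d the flask's target went from 54.7% to 54.8%, while side product rose from 1.82% to 6.82% and dormant form fell from 30.7% to 27.0%. Monday's s = 0.508 reckons 54.9% of target for the flask, which held 54.8% at 6.00 d. For the neighbouring flask with 1.2 M of electrophile, s reckons target at 13.7% of that charge, and that flask held 13.1% at 6.00 d.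

Readings and results were generated by integration with constants of no real substance, noise included.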